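## The problem

Compound 23 is a linear trimer of (−)-epicatechin 3-O-gallate: C4 of unit 1 is bonded to C6 of unit 2 (the ring A carbon between O5 and O7, para to O1), and C4 of unit 2 is bonded to C8 of unit 3. It has eight stereocentres: every ring C is 2R,3R (2,3-cis), and each interflavan bond is trans to the neighbouring 3-O-galloyl group. Ordinary C4-cation chemistry attacks C8 of a flavan nucleophile, so the 4→8 bond is easy and the 4→6 bond is the regiochemical problem. Within a unit, the C3 acyloxy group can direct C4 and an alkene or epoxide geometry can tie C2 to C3, but the units are too far apart to control one another, so each needs its own source of absolute configuration. The 21 free phenols are oxidation- and base-sensitive, the gallate esters are base-labile and the interflavan bonds cleave in protic acid, so the phenols must stay masked until one neutral final step. The enabling feature is ring C of unit 1: its three contiguous stereocentres C2, C3 and C4 end at a C4 that is bonded to an arene carbon flanked by two oxygens with a third oxygen para. That carbon can therefore arrive as the formyl carbon of a symmetric 2,4,6-trioxygenated benzaldehyde, and ring C can be assembled from a phenol (ring A), this aldehyde (C4 plus ring A of unit 2) and a Z-enol gallate (C2, C3, ring B and the ester) through an ortho-quinone methide. The para oxygen later becomes O1 of unit 2, and both carbons ortho to it are equivalent, so no 6-versus-8 choice ever arises.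

## Retrosynthesis

**23 ⇒ 22.** The 21 O–benzyl bonds are cut last. Benzyl ethers survive every acid, base and palladium step of the route and fall together under neutral hydrogenolysis, which the esters and interflavan bonds tolerate.

**22 ⇒ 17 + 20.** Two bonds to C4 of unit 2 are cut, C4–C8 (unit 3) and C4–C4a (unit 2), so that C4 becomes the carbon of a diethyl acetal. Cutting only the interflavan bond would require a C4 leaving group on a preformed unit 1–unit 2 dimer, and a benzylic oxidation could not spare the more activated diarylmethine C4–H of unit 1. Precursor 17 has one ring and one stereocentre fewer, and unit 3 becomes the chiral-pool monomer 20. The forward reaction must close ring C onto either of two equivalent carbons ortho to the ether oxygen, then let C8 of 20 capture the C4 cation trans to the participating gallate.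

**17 ⇒ 16 + 6, then 16 ⇒ 12 + 15.** The ester is cut first, then the O1–C2 ether bond of unit 2. Opening cis-epoxide 15 at its benzylic carbon with the phenoxide of 12 inverts that carbon and delivers the relative configuration that becomes 2,3-cis. A Mitsunobu etherification would need inversion at an ionisation-prone, electron-rich benzylic alcohol, and an allylic etherification would set C2 only and leave four more steps to reach the acetal. Epoxide 15 carries both stereocentres and the masked aldehyde in ten heavy atoms beyond ring B.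

**15 ⇒ 14 ⇒ 13 ⇒ 5.** The epoxide oxygen is removed to give Z-alkene 14, the alkene is taken back to alkyne 13, and the acetal carbon is cut from arylacetylene 5. Asymmetric epoxidation of a cis-β-substituted styrene is the best case for (salen)manganese catalysis, and 5 is shared with the enol gallate.

**12 ⇒ 11.** The O–allyl bond is restored. Allyl is inert to the acid of the key step and is removed by zerovalent palladium without touching benzyl ethers or the ester.

**11 ⇒ 8 + 3 + 7 (key disconnection).** C4–C4a, C3–C4 and O1–C2 of unit 1 are cut together. Against a stepwise build-up from epicatechin this removes the regiochemical problem, because the aldehyde is symmetric, and reduces a compound with three stereocentres to three achiral pieces. The forward reaction must outrun a second arylation of the quinone methide, use the acyloxy-bearing carbon of 7 as the nucleophile, give 2,3-cis-3,4-trans and choose one enantiomer. The plan is strengthened by keeping phenol 8 scarce (slow addition) and by removing water with sieves.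

**Building blocks.** Enol ester 7 is cut at the O–vinyl bond to alkyne 5 and acid 6. Alkyne 5 comes from aldehyde 4 by one-carbon homologation. Aldehyde 3 comes from 1 through 2 by two etherifications of differing selectivity. Monomer 20 comes from (−)-epicatechin 18 through 19.

## Roads not taken

Alternative 1: The bond between C6 of unit 2 and the future C4 of unit 1 is cut at the ketone level, together with the C7–O bond. In the forward step fluoride releases an aryne from an ortho-silyl aryl triflate, and a carboxylic acid holding C2, C3 and the future C4 of unit 1 inserts, its oxygen going to C7 and its acyl carbon to C6, to give the ortho-hydroxyaryl ketone A1. Its merits are real: the 4→6 junction is fixed by the insertion, C2 and C3 can come from reliable dihydroxylation chemistry, and aryne insertion into acid C–O bonds is known for simple acids. For this target the weak points are that no ring closes, so ring C of unit 1 must still be closed onto the ketone and C4 reduced to the trans configuration. The C3 stereocentre of A1 sits between a ketone and a β-aryloxy leaving group and is exposed to epimerisation and elimination under fluoride. Aryne regioselectivity rests on a single flanking alkoxy group. Alternative 1 is better in that it needs no new asymmetric catalysis; the chosen plan sets against this a key step that closes the ring and sets C2 to C4 at once, avoids any enolisable α-acyloxy ketone, and reaches the same regiochemical certainty through the symmetry of 3 in fewer steps.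

Alternative 2: Two bonds of ring A of unit 2 are cut (C6–C7 and C5–C4a). Heating an alkoxycyclobutenone with a unit 1 flavan that carries a siloxyethynyl group at C4 would build the ring as phenol A2, with free O7, silylated O5 and an allylated para oxygen. Unit 1 would come from the chiral pool, so its three stereocentres are secure, and the benzannulation fixes the substitution pattern by construction; on stereochemical security this road is better than the chosen one. Its cost is length and fragility: a 4β-alkynyl flavan must be made and turned into a siloxyalkyne at a hindered, acid-sensitive benzylic position, the annulation is thermal, O3 of A2 is a silyl ether so the gallate must be exchanged in later, and O5 and O7 are differentiated although both end as free phenols. Ring C of unit 2 still has to be built afterwards. The chosen plan answers with three achiral components in one step and no chiral-pool dependence for unit 1.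

Alternative 3: C4–C4a of unit 3 is cut last. Constant-current oxidation in methanol would couple the terminal carbon of a 2-methoxyallyl aryl ether with the cap ring to give ketal A3. Its one advantage is that the unit 2–unit 3 bond is made earlier with a small arene and not with a bulky monomer. Against it, A3 leaves C2 of unit 3 undefined, and the many benzylated phloroglucinol and catechol rings have oxidation potentials close to that of the enol ether, so the anode is unlikely to be selective. Ketal hydrolysis, cis-selective reduction and galloylation would then follow on the whole trimer. Unit 3 is simply the natural monomer, which the chosen plan takes from 18 in two steps, so this road compares poorly on step economy and stereocontrol.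

Key step: step 5

Assumption: the sense of asymmetric induction in steps 5 and 9 is assigned by analogy with simpler substrates; if it proves opposite, the mirror-image catalyst is used and nothing else changes.

## Steps

Step 1
Reactants: 1 2,4,6-trihydroxybenzaldehyde
Product: 2 4-(allyloxy)-2,6-dihydroxybenzaldehyde
Conditions: allyl bromide (1.05 equiv), KHCO3, DMF, rt
Reagents that add atoms: allyl bromide, C=CCBr
Why: Williamson etherification; the 4-hydroxyl is the most acidic (para to the formyl group) and the only one not hydrogen-bonded to the carbonyl, so a weak base and one equivalent of halide should alkylate it selectively.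

Step 2
Reactants: 2 4-(allyloxy)-2,6-dihydroxybenzaldehyde
Product: 3 4-(allyloxy)-2,6-bis(benzyloxy)benzaldehyde
Conditions: BnBr (2.3 equiv), K2CO3, DMF, 60 °C
Reagents that add atoms: benzyl bromide, BrCc1ccccc1
Why: Williamson etherification of the two hydrogen-bonded phenols under more forcing conditions; the allyl ether now marks the oxygen that will become O1 of unit 2.

Step 3
Reactants: 4 3,4-bis(benzyloxy)benzaldehyde
Product: 5 1,2-bis(benzyloxy)-4-ethynylbenzene
Conditions: dimethyl (1-diazo-2-oxopropyl)phosphonate, K2CO3, MeOH/THF, rt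
Reagents that add atoms: dimethyl (1-diazo-2-oxopropyl)phosphonate, CC(=O)C(=[N+]=[N-])P(=O)(OC)OC
Why: Seyferth–Gilbert homologation in its Ohira–Bestmann form; the mild carbonate conditions suit a non-enolisable, electron-rich aldehyde.

Step 4
Reactants: 5 1,2-bis(benzyloxy)-4-ethynylbenzene; 6 3,4,5-tris(benzyloxy)benzoic acid
Product: 7 (Z)-2-[3,4-bis(benzyloxy)phenyl]ethenyl 3,4,5-tris(benzyloxy)benzoate
Conditions: Ru(η3-2-methylallyl)2(Ph2P(CH2)4PPh2) (3 mol%), toluene, 65 °C
Reagents that add atoms: none
Why: Ruthenium-catalysed anti-Markovnikov addition of a carboxylic acid to a terminal alkyne through a vinylidene complex; external attack of the carboxylate on the vinylidene carbon should give the Z-enol ester, the geometry that later becomes the 2,3-cis relation.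

Step 5
Reactants: 8 3,5-bis(benzyloxy)phenol; 3 4-(allyloxy)-2,6-bis(benzyloxy)benzaldehyde; 7 (Z)-2-[3,4-bis(benzyloxy)phenyl]ethenyl 3,4,5-tris(benzyloxy)benzoate
Product: 11 4β-[4-(allyloxy)-2,6-bis(benzyloxy)phenyl]-5,7,3′,4′-tetra-O-benzyl-(−)-epicatechin 3-O-[3,4,5-tris(benzyloxy)benzoate] (2R,3R,4S; 2,3-cis-3,4-trans), via benzhydrol 9 (not isolated), via ortho-quinone methide 10 (not isolated)
Conditions: (R)-3,3′-bis(2,4,6-triisopropylphenyl)-1,1′-binaphthyl-2,2′-diyl hydrogen phosphate (10 mol%), 5 Å molecular sieves, CH2Cl2, −20 °C → rt, 7 in excess (1.5 equiv), 8 added over 6 h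
Reagents that add atoms: none
Why: Proposed new method: the acid first promotes ortho-selective Friedel–Crafts hydroxyalkylation of 8 by 3 (the phosphate bridges the phenolic OH and the activated formyl group) to benzhydrol 9, which loses water to the ortho-quinone methide 10, held as a hydrogen-bonded ion pair with the chiral phosphate. 10 then adds the Z-enol ester 7 in an inverse-electron-demand oxa-[4+2] cycloaddition; the closest known reaction types are the acid-catalysed three-component phenol–aldehyde–styrene synthesis of 2,4-diarylchromans and the chiral phosphoric acid catalysed [4+2] reactions of ortho-quinone methides with styrenes, and the β-acyloxystyrene partner is the untested element. Ring C is closed here as a six-membered ring by the cycloaddition itself, asynchronously: C3–C4 forms ahead of O1–C2 while positive charge builds at C2, where the 3,4-bis(benzyloxy)phenyl group carries it. The same charge distribution fixes the regiochemistry, since the para-alkoxyaryl group is a far better donor than the acyloxy group, so the acyloxy-bearing carbon is the nucleophilic terminus and becomes C3. C2 and C3 are set cis by suprafacial transfer of the Z geometry of 7; C4 is set trans to C3 because the 2,6-disubstituted aryl group on the methide carbon is pushed pseudo-axial by peri strain with the C5 benzyloxy group, and only the approach that places the acyloxy group anti to it lets the C2 aryl group stay equatorial, free of a 1,3-diaxial aryl–aryl contact. The absolute configuration has no source other than the binaphthyl phosphate bound to the methide oxygen, which blocks one face of 10. Beyond regio-, diastereo- and enantioselectivity the step needs chemoselectivity, because 8 itself can add to 10; this is met by keeping 8 scarce and by sieves that also remove the water that would hydrolyse 7. The symmetry of 3 ensures that the ring A precursor of unit 2 carries its oxygen para to the new C4–aryl bond.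

Step 6
Reactants: 11 4β-[4-(allyloxy)-2,6-bis(benzyloxy)phenyl]-5,7,3′,4′-tetra-O-benzyl-(−)-epicatechin 3-O-[3,4,5-tris(benzyloxy)benzoate]
Product: 12 4β-[2,6-bis(benzyloxy)-4-hydroxyphenyl]-5,7,3′,4′-tetra-O-benzyl-(−)-epicatechin 3-O-[3,4,5-tris(benzyloxy)benzoate] (2R,3R,4S)
Conditions: Pd(PPh3)4 (5 mol%), morpholine, THF, rt
Reagents that add atoms: none
Why: Tsuji–Trost deallylation; zerovalent palladium ionises the aryl allyl ether and morpholine traps the allyl fragment, while benzyl ethers, the ester and the stereocentres are untouched.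

Step 7
Reactants: 5 1,2-bis(benzyloxy)-4-ethynylbenzene
Product: 13 1,2-bis(benzyloxy)-4-(3,3-diethoxyprop-1-yn-1-yl)benzene
Conditions: EtMgBr, THF, 0 °C → rt; then HC(OEt)3, toluene, 90 °C
Reagents that add atoms: triethyl orthoformate, CCOC(OCC)OCC
Why: Bodroux–Chichibabin-type reaction of the alkynyl Grignard reagent with an orthoformate; it introduces the future C4 of unit 2 at the aldehyde oxidation level, already masked as an acetal.

Step 8
Reactants: 13 1,2-bis(benzyloxy)-4-(3,3-diethoxyprop-1-yn-1-yl)benzene
Product: 14 (Z)-1,2-bis(benzyloxy)-4-(3,3-diethoxyprop-1-en-1-yl)benzene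
Conditions: H2 (1 atm), Pd/CaCO3 poisoned with Pb(OAc)2 (Lindlar catalyst), quinoline, EtOAc, rt
Reagents that add atoms: none
Why: Lindlar semihydrogenation; syn delivery of hydrogen gives the Z-alkene, and benzyl ethers are stable on the poisoned catalyst.

Step 9
Reactants: 14 (Z)-1,2-bis(benzyloxy)-4-(3,3-diethoxyprop-1-en-1-yl)benzene
Product: 15 (2S,3S)-2-[3,4-bis(benzyloxy)phenyl]-3-(diethoxymethyl)oxirane (cis)
Conditions: (S,S)-[N,N′-bis(3,5-di-tert-butylsalicylidene)cyclohexane-1,2-diaminato]MnCl (5 mol%), mCPBA, N-methylmorpholine N-oxide, CH2Cl2, −78 °C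
Reagents that add atoms: 3-chloroperoxybenzoic acid (mCPBA), O=C(OO)c1cccc(Cl)c1
Why: Jacobsen–Katsuki epoxidation; cis-β-substituted styrenes are its best substrate class, and the chiral manganese oxo species delivers oxygen to one enantioface, the (S,S) catalyst being chosen by analogy with cis-β-methylstyrene and cis-cinnamates. The low-temperature peracid protocol should limit leakage to the trans-epoxide.

Step 10
Reactants: 12 4β-[2,6-bis(benzyloxy)-4-hydroxyphenyl]-5,7,3′,4′-tetra-O-benzyl-(−)-epicatechin 3-O-[3,4,5-tris(benzyloxy)benzoate]; 15 (2S,3S)-2-[3,4-bis(benzyloxy)phenyl]-3-(diethoxymethyl)oxirane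
Product: 16 ether of 12 in which the phenolic oxygen carries the (1R,2S)-1-[3,4-bis(benzyloxy)phenyl]-3,3-diethoxy-2-hydroxypropyl group
Conditions: Cs2CO3 (0.3 equiv), DMF, 70 °C, 15 in excess (1.5 equiv)
Reagents that add atoms: none
Why: Base-catalysed opening of an aryl epoxide by a phenoxide, SN2 at the benzylic carbon (the other carbon is deactivated by the adjacent acetal) with inversion; this turns the cis-epoxide into the relative configuration that becomes 2,3-cis in ring C of unit 2. Both stereocentres come from 15, and the substoichiometric base should spare the gallate ester.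

Step 11
Reactants: 16 hydroxy acetal ether of 12; 6 3,4,5-tris(benzyloxy)benzoic acid
Product: 17 ether of 12 in which the phenolic oxygen carries the (1R,2S)-1-[3,4-bis(benzyloxy)phenyl]-3,3-diethoxy-2-{[3,4,5-tris(benzyloxy)benzoyl]oxy}propyl group
Conditions: DCC, DMAP, CH2Cl2, rt
Reagents that add atoms: none
Why: Steglich esterification of the hindered secondary alcohol; no stereocentre is touched and the acetal and ethers are inert.

Step 12
Reactants: 18 (−)-epicatechin
Product: 19 5,7,3′,4′-tetra-O-benzyl-(−)-epicatechin
Conditions: BnBr (4.4 equiv), K2CO3, DMF, 0 °C → rt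
Reagents that add atoms: benzyl bromide, BrCc1ccccc1
Why: Williamson benzylation of the four phenols; carbonate does not deprotonate the aliphatic 3-hydroxyl, which stays free, and the mild temperature should avoid epimerisation at C2.

Step 13
Reactants: 19 5,7,3′,4′-tetra-O-benzyl-(−)-epicatechin; 6 3,4,5-tris(benzyloxy)benzoic acid
Product: 20 5,7,3′,4′-tetra-O-benzyl-(−)-epicatechin 3-O-[3,4,5-tris(benzyloxy)benzoate]
Conditions: DCC, DMAP, CH2Cl2, rt
Reagents that add atoms: none
Why: Steglich esterification; it gives the unit 3 nucleophile with its 2R,3R stereocentres taken from the chiral pool.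

Step 14
Reactants: 17 gallate acetal ether of 12; 20 5,7,3′,4′-tetra-O-benzyl-(−)-epicatechin 3-O-[3,4,5-tris(benzyloxy)benzoate]
Product: 22 per-O-benzyl (21 benzyl ethers) derivative of epicatechin gallate-(4β→6)-epicatechin gallate-(4β→8)-epicatechin gallate, via 4-ethoxyflavan 21 (not isolated)
Conditions: 20 (4 equiv), TMSOTf (2.2 equiv), CH2Cl2, −78 → −30 °C; Et3N quench
Reagents that add atoms: none
Why: The Lewis acid ionises the acetal to an oxocarbenium ion, which closes ring C of unit 2 by six-membered Friedel–Crafts attack of either equivalent carbon ortho to the ether oxygen (21); 21 then ionises to the C4 benzylic cation, which C8 of 20 captures, the established mode of procyanidin chain extension. The new C4 centre is set trans to C3 by participation of the neighbouring galloyl carbonyl group, C8 is the known site of attack in 5,7-dibenzyloxyflavans, and the excess of 20 should suppress self-condensation.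

Step 15
Reactants: 22 per-O-benzyl trimer
Product: 23 (−)-epicatechin 3-O-gallate-(4β→6)-(−)-epicatechin 3-O-gallate-(4β→8)-(−)-epicatechin 3-O-gallate (CNP0183218.1)
Conditions: H2 (1 atm), Pd(OH)2/C, THF/MeOH/H2O (20:1:1), rt
Reagents that add atoms: none
Why: Hydrogenolysis of all 21 benzyl ethers under neutral conditions; the esters, the interflavan bonds and all eight stereocentres are not affected, as in deprotections of benzylated procyanidin gallates.

## Compound list

1 | 2,4,6-trihydroxybenzaldehyde | O=Cc1c(O)cc(O)cc1O | starting material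
2 | 4-(allyloxy)-2,6-dihydroxybenzaldehyde | O=Cc1c(O)cc(OCC=C)cc1O | intermediate
3 | 4-(allyloxy)-2,6-bis(benzyloxy)benzaldehyde | O=Cc1c(OCc2ccccc2)cc(OCC=C)cc1OCc2ccccc2 | intermediate
4 | 3,4-bis(benzyloxy)benzaldehyde | O=Cc1ccc(OCc2ccccc2)c(OCc2ccccc2)c1 | starting material
5 | 1,2-bis(benzyloxy)-4-ethynylbenzene | C#Cc1ccc(OCc2ccccc2)c(OCc2ccccc2)c1 | intermediate
6 | 3,4,5-tris(benzyloxy)benzoic acid | OC(=O)c1cc(OCc2ccccc2)c(OCc2ccccc2)c(OCc2ccccc2)c1 | starting material
7 | (Z)-2-[3,4-bis(benzyloxy)phenyl]ethenyl 3,4,5-tris(benzyloxy)benzoate | O=C(O/C=C\c1ccc(OCc2ccccc2)c(OCc2ccccc2)c1)c1cc(OCc2ccccc2)c(OCc2ccccc2)c(OCc2ccccc2)c1 | intermediate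
8 | 3,5-bis(benzyloxy)phenol | Oc1cc(OCc2ccccc2)cc(OCc2ccccc2)c1 | starting material
9 | 2-{[4-(allyloxy)-2,6-bis(benzyloxy)phenyl](hydroxy)methyl}-3,5-bis(benzyloxy)phenol (carbinol configuration not defined) | OC(c1c(O)cc(OCc2ccccc2)cc1OCc2ccccc2)c1c(OCc2ccccc2)cc(OCC=C)cc1OCc2ccccc2 | intermediate (not isolated)
10 | 6-{[4-(allyloxy)-2,6-bis(benzyloxy)phenyl]methylidene}-3,5-bis(benzyloxy)cyclohexa-2,4-dien-1-one (alkene geometry not defined) | O=C1C=C(OCc2ccccc2)C=C(OCc2ccccc2)C1=Cc1c(OCc2ccccc2)cc(OCC=C)cc1OCc2ccccc2 | intermediate (not isolated)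
11 | 4β-[4-(allyloxy)-2,6-bis(benzyloxy)phenyl]-5,7,3′,4′-tetra-O-benzyl-(−)-epicatechin 3-O-[3,4,5-tris(benzyloxy)benzoate] (2R,3R,4S) | O=C(O[C@@H]1[C@@H](c3c(OCc5ccccc5)cc(OCC=C)cc3OCc5ccccc5)c2c(OCc5ccccc5)cc(OCc5ccccc5)cc2O[C@@H]1c6ccc(OCc5ccccc5)c(OCc5ccccc5)c6)c6cc(OCc5ccccc5)c(OCc5ccccc5)c(OCc5ccccc5)c6 | intermediate
12 | 4β-[2,6-bis(benzyloxy)-4-hydroxyphenyl]-5,7,3′,4′-tetra-O-benzyl-(−)-epicatechin 3-O-[3,4,5-tris(benzyloxy)benzoate] (2R,3R,4S) | O=C(O[C@@H]1[C@@H](c3c(OCc5ccccc5)cc(O)cc3OCc5ccccc5)c2c(OCc5ccccc5)cc(OCc5ccccc5)cc2O[C@@H]1c6ccc(OCc5ccccc5)c(OCc5ccccc5)c6)c6cc(OCc5ccccc5)c(OCc5ccccc5)c(OCc5ccccc5)c6 | intermediate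
13 | 1,2-bis(benzyloxy)-4-(3,3-diethoxyprop-1-yn-1-yl)benzene | CCOC(OCC)C#Cc1ccc(OCc2ccccc2)c(OCc2ccccc2)c1 | intermediate
14 | (Z)-1,2-bis(benzyloxy)-4-(3,3-diethoxyprop-1-en-1-yl)benzene | CCOC(OCC)/C=C\c1ccc(OCc2ccccc2)c(OCc2ccccc2)c1 | intermediate
15 | (2S,3S)-2-[3,4-bis(benzyloxy)phenyl]-3-(diethoxymethyl)oxirane (cis) | CCOC(OCC)[C@H]1O[C@H]1c1ccc(OCc2ccccc2)c(OCc2ccccc2)c1 | intermediate
16 | 12 etherified at its phenolic oxygen with the (1R,2S)-1-[3,4-bis(benzyloxy)phenyl]-3,3-diethoxy-2-hydroxypropyl group | O=C(O[C@@H]1[C@@H](c3c(OCc5ccccc5)cc(O[C@H](c6ccc(OCc5ccccc5)c(OCc5ccccc5)c6)[C@H](O)C(OCC)OCC)cc3OCc5ccccc5)c2c(OCc5ccccc5)cc(OCc5ccccc5)cc2O[C@@H]1c6ccc(OCc5ccccc5)c(OCc5ccccc5)c6)c6cc(OCc5ccccc5)c(OCc5ccccc5)c(OCc5ccccc5)c6 | intermediate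
17 | 16 esterified at the side-chain hydroxyl with 3,4,5-tris(benzyloxy)benzoic acid (side chain 1R,2S) | O=C(O[C@@H]1[C@@H](c3c(OCc5ccccc5)cc(O[C@H](c6ccc(OCc5ccccc5)c(OCc5ccccc5)c6)[C@H](OC(=O)c6cc(OCc5ccccc5)c(OCc5ccccc5)c(OCc5ccccc5)c6)C(OCC)OCC)cc3OCc5ccccc5)c2c(OCc5ccccc5)cc(OCc5ccccc5)cc2O[C@@H]1c6ccc(OCc5ccccc5)c(OCc5ccccc5)c6)c6cc(OCc5ccccc5)c(OCc5ccccc5)c(OCc5ccccc5)c6 | intermediate
18 | (−)-epicatechin (2R,3R) | O[C@@H]1Cc2c(O)cc(O)cc2O[C@@H]1c1ccc(O)c(O)c1 | starting material
19 | 5,7,3′,4′-tetra-O-benzyl-(−)-epicatechin | O[C@@H]1Cc2c(OCc5ccccc5)cc(OCc5ccccc5)cc2O[C@@H]1c6ccc(OCc5ccccc5)c(OCc5ccccc5)c6 | intermediate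
20 | 5,7,3′,4′-tetra-O-benzyl-(−)-epicatechin 3-O-[3,4,5-tris(benzyloxy)benzoate] | O=C(O[C@@H]1Cc2c(OCc5ccccc5)cc(OCc5ccccc5)cc2O[C@@H]1c6ccc(OCc5ccccc5)c(OCc5ccccc5)c6)c6cc(OCc5ccccc5)c(OCc5ccccc5)c(OCc5ccccc5)c6 | intermediate
21 | benzylated epicatechin gallate-(4β→6)-4-ethoxyepicatechin gallate (units 1 and 2 ring-closed; C4 of unit 2 not defined) | O=C(O[C@@H]1[C@@H](c3c(OCc5ccccc5)cc4c(c3OCc5ccccc5)C(OCC)[C@@H](OC(=O)c6cc(OCc5ccccc5)c(OCc5ccccc5)c(OCc5ccccc5)c6)[C@@H](c6ccc(OCc5ccccc5)c(OCc5ccccc5)c6)O4)c2c(OCc5ccccc5)cc(OCc5ccccc5)cc2O[C@@H]1c6ccc(OCc5ccccc5)c(OCc5ccccc5)c6)c6cc(OCc5ccccc5)c(OCc5ccccc5)c(OCc5ccccc5)c6 | intermediate (not isolated)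
22 | per-O-benzyl (21 benzyl ethers) epicatechin gallate-(4β→6)-epicatechin gallate-(4β→8)-epicatechin gallate | O=C(O[C@@H]1[C@@H](c3c(OCc5ccccc5)cc4c(c3OCc5ccccc5)[C@H](c7c(OCc5ccccc5)cc(OCc5ccccc5)c8c7O[C@H](c6ccc(OCc5ccccc5)c(OCc5ccccc5)c6)[C@H](OC(=O)c6cc(OCc5ccccc5)c(OCc5ccccc5)c(OCc5ccccc5)c6)C8)[C@@H](OC(=O)c6cc(OCc5ccccc5)c(OCc5ccccc5)c(OCc5ccccc5)c6)[C@@H](c6ccc(OCc5ccccc5)c(OCc5ccccc5)c6)O4)c2c(OCc5ccccc5)cc(OCc5ccccc5)cc2O[C@@H]1c6ccc(OCc5ccccc5)c(OCc5ccccc5)c6)c6cc(OCc5ccccc5)c(OCc5ccccc5)c(OCc5ccccc5)c6 | intermediate
23 | (−)-epicatechin 3-O-gallate-(4β→6)-(−)-epicatechin 3-O-gallate-(4β→8)-(−)-epicatechin 3-O-gallate (all 2R,3R; both interflavan bonds trans to the adjacent 3-O-galloyl group) | O=C(O[C@@H]1[C@@H](c2c(O)cc3c(c2O)[C@H](c2c(O)cc(O)c4c2O[C@H](c2ccc(O)c(O)c2)[C@H](OC(=O)c2cc(O)c(O)c(O)c2)C4)[C@@H](OC(=O)c2cc(O)c(O)c(O)c2)[C@@H](c2ccc(O)c(O)c2)O3)c2c(O)cc(O)cc2O[C@@H]1c1ccc(O)c(O)c1)c1cc(O)c(O)c(O)c1 | target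

## Step count and least certain steps

Total: 15 steps. Longest linear sequence: 8 steps (for example steps 1, 2, 5, 6, 10, 11, 14, 15).

**Step 5 (proposed new method).** Three processes are most likely to fail it. First, the quinone methide may be consumed by a second Friedel–Crafts addition of phenol 8, or the hindered, electron-rich aldehyde may fail to condense under so weak an acid. Second, cycloaddition of the deactivated, Z-configured enol ester may be slow, leaving time for acyl transfer from 7 to 8 and for hydrolysis of 7. Third, the 2,3-cis relation may be lost by bond rotation in a long-lived C2 benzylic cation, or facial selectivity may be poor because 7 offers the catalyst no second binding point.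

The fallback uses known chiral-pool chemistry, sets out from 19 and 8, and comes back at 12. Benzylic oxidation of 19 with DDQ in the presence of 2-ethoxyethanol should give 4β-(2-ethoxyethoxy)-5,7,3′,4′-tetra-O-benzyl-(−)-epicatechin F1. Steglich esterification of F1 with 6 should give its 3-O-[3,4,5-tris(benzyloxy)benzoate] F2. Phenol 8 is silylated (i-Pr3SiCl, imidazole) to [3,5-bis(benzyloxy)phenoxy]triisopropylsilane F3. Friedel–Crafts coupling of F2 with excess F3 (TMSOTf, CH2Cl2, −78 °C) should give 4β-[2,6-bis(benzyloxy)-4-(triisopropylsilyloxy)phenyl]-5,7,3′,4′-tetra-O-benzyl-(−)-epicatechin 3-O-[3,4,5-tris(benzyloxy)benzoate] F4. In this coupling the gallate directs the arene trans, and the bulky silyl ether screens both carbons next to it, so attack should go para to silicon; any isomer from attack next to the silyl ether is removed at this stage. Bu4NF buffered with acetic acid then frees the phenol and gives 12.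

**Step 14.** The first oxocarbenium ion may be intercepted by 20 before ring closure, so that C4 is set in an uncontrolled cyclisation. The C4 cation may also be taken by the free C8 of unit 2 or by ring A of unit 1 of another molecule (oligomerisation), lose a proton to a flav-3-ene, or the acid may start to cleave the interflavan bond already present.

The fallback separates ring closure from chain extension and changes the mode of activation; it sets out from 17 and comes back at 22. Treating 17 with BF3·OEt2 and 1.1 equivalents of benzyl mercaptan (CH2Cl2, −40 °C) should close ring C and trap C4 as the isolable 4β-benzylthio derivative of the benzylated unit 1–unit 2 dimer F5. F5 is then activated with the thiophile AgBF4 in the presence of 20 (THF, 0 °C), the classical thioether route to interflavan bonds, to give 22.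

**Step 9.** Oxygen transfer from manganese is stepwise, and with so electron-rich an aryl group the radical intermediate may rotate before closure, leaking to the trans-epoxide. Enantioface discrimination may be incomplete for this new substrate, and the acid-labile epoxide may rearrange during isolation.

The fallback replaces metal-oxo transfer by dioxirane transfer; it sets out from 14 and comes back at 15. A Shi epoxidation with a ketone catalyst of the oxazolidinone-fused type developed for cis-alkenes (Oxone, K2CO3 buffer, aqueous MeCN) passes through a concerted spiro transition state that cannot isomerise the alkene and runs at basic pH, which protects the epoxide. This fallback makes no compound outside the list (entry F0).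

## Further compounds

F1 | step 5 | 4β-(2-ethoxyethoxy)-5,7,3′,4′-tetra-O-benzyl-(−)-epicatechin | O[C@@H]1[C@@H](OCCOCC)c2c(OCc5ccccc5)cc(OCc5ccccc5)cc2O[C@@H]1c6ccc(OCc5ccccc5)c(OCc5ccccc5)c6
F2 | step 5 | 4β-(2-ethoxyethoxy)-5,7,3′,4′-tetra-O-benzyl-(−)-epicatechin 3-O-[3,4,5-tris(benzyloxy)benzoate] | O=C(O[C@@H]1[C@@H](OCCOCC)c2c(OCc5ccccc5)cc(OCc5ccccc5)cc2O[C@@H]1c6ccc(OCc5ccccc5)c(OCc5ccccc5)c6)c6cc(OCc5ccccc5)c(OCc5ccccc5)c(OCc5ccccc5)c6
F3 | step 5 | [3,5-bis(benzyloxy)phenoxy]triisopropylsilane | CC(C)[Si](Oc1cc(OCc2ccccc2)cc(OCc2ccccc2)c1)(C(C)C)C(C)C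
F4 | step 5 | 4β-[2,6-bis(benzyloxy)-4-(triisopropylsilyloxy)phenyl]-5,7,3′,4′-tetra-O-benzyl-(−)-epicatechin 3-O-[3,4,5-tris(benzyloxy)benzoate] | O=C(O[C@@H]1[C@@H](c3c(OCc5ccccc5)cc(O[Si](C(C)C)(C(C)C)C(C)C)cc3OCc5ccccc5)c2c(OCc5ccccc5)cc(OCc5ccccc5)cc2O[C@@H]1c6ccc(OCc5ccccc5)c(OCc5ccccc5)c6)c6cc(OCc5ccccc5)c(OCc5ccccc5)c(OCc5ccccc5)c6
F5 | step 14 | benzylated epicatechin gallate-(4β→6)-4β-(benzylthio)epicatechin gallate (benzylthio group trans to the 3-O-galloyl group of unit 2) | O=C(O[C@@H]1[C@@H](c3c(OCc5ccccc5)cc4c(c3OCc5ccccc5)[C@H](SCc5ccccc5)[C@@H](OC(=O)c6cc(OCc5ccccc5)c(OCc5ccccc5)c(OCc5ccccc5)c6)[C@@H](c6ccc(OCc5ccccc5)c(OCc5ccccc5)c6)O4)c2c(OCc5ccccc5)cc(OCc5ccccc5)cc2O[C@@H]1c6ccc(OCc5ccccc5)c(OCc5ccccc5)c6)c6cc(OCc5ccccc5)c(OCc5ccccc5)c(OCc5ccccc5)c6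
F0 | step 9 | none | none
A1 | alternative 1 | ortho-hydroxyaryl ketone joining C6 of the unit 2 ring A precursor to the future C4 of unit 1 (benzyl-protected, 3-O-gallate, 3,5-bis(benzyloxy)phenyl ether at C2) | C=CCOc1cc(OCc2ccccc2)c(C(=O)[C@@H](OC(=O)c6cc(OCc5ccccc5)c(OCc5ccccc5)c(OCc5ccccc5)c6)[C@@H](c6ccc(OCc5ccccc5)c(OCc5ccccc5)c6)Oc3cc(OCc5ccccc5)cc(OCc5ccccc5)c3)c(O)c1
A2 | alternative 2 | 4β-[4-(allyloxy)-2-hydroxy-6-(triisopropylsilyloxy)phenyl]-5,7,3′,4′-tetra-O-benzyl-3-O-(tert-butyldimethylsilyl)-(−)-epicatechin | CC(C)(C)[Si](C)(C)O[C@@H]1[C@@H](c3c(O)cc(OCC=C)cc3O[Si](C(C)C)(C(C)C)C(C)C)c2c(OCc5ccccc5)cc(OCc5ccccc5)cc2O[C@@H]1c6ccc(OCc5ccccc5)c(OCc5ccccc5)c6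
A3 | alternative 3 | benzyl-protected trimer with unit 3 as its flavan-3-one dimethyl ketal (C2 of unit 3 not defined) | O=C(O[C@@H]1[C@@H](c2c(OCc5ccccc5)cc3c(c2OCc5ccccc5)[C@H](c2c(OCc5ccccc5)cc(OCc5ccccc5)c4c2OC(c6ccc(OCc5ccccc5)c(OCc5ccccc5)c6)C(OC)(OC)C4)[C@@H](OC(=O)c6cc(OCc5ccccc5)c(OCc5ccccc5)c(OCc5ccccc5)c6)[C@@H](c6ccc(OCc5ccccc5)c(OCc5ccccc5)c6)O3)c2c(OCc5ccccc5)cc(OCc5ccccc5)cc2O[C@@H]1c6ccc(OCc5ccccc5)c(OCc5ccccc5)c6)c6cc(OCc5ccccc5)c(OCc5ccccc5)c(OCc5ccccc5)c6
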